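- Late in the beta run, the substrate left times the time holds roughly steady. With substrate as a fraction of its charge, this product reads 0.100 min at 1.00 min and 0.0720 min at 6.00 min, and the last 3 readings average 0.0883 min.
- Substrate and target sum to 99.9 % at the last beta reading, so target is reckoned as the charge minus the small substrate remainder.

common to all: substrate 0.050 M; enzyme 13 µM
- beta: impurity 4.6 µM; run made earlier
- flask: impurity 9.2 µM; time 20 min

- beta (time / min: substrate / %, target / %): 1.00: 10.0, 89.9; 2.00: 4.5, 95.0; 3.00: 2.8, 96.8; 4.00: 2.2, 97.2; 5.00: 2.1, 98.3; 6.00: 1.2, 98.7

(each reading ± 0.5 percentage points)

- no earlier run changes the charge of impurity; that part of a forecast is a guess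

- the species in which most of what was charged as substrate, at 20 min sits (substrate / target)
- the largest share itself, whichever of these holds it, in percent of the substrate charged

- A bench rule says that, at equal substrate charge, equal enzyme times time gives equal conversion.
- No earlier run changes the impurity, so its effect is a guess: here each impurity is taken to remove one enzyme.
- The working enzyme, the enzyme charge minus the impurity charge, is then 3.80 µM in the flask and 8.40 µM in the beta run.
- So 20 min in the flask equals 9.05 min of beta time, which lies past the last reading.
- Carrying the steady product on to that beta time, an extrapolation of scattered readings, leaves 0.976 % of substrate and gives 99.0 % of target.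
- The border is a ratio, impurity charge over enzyme charge: 0.708 in the flask and 0.354 in the beta run.
- The working enzyme reaches zero at a ratio of 1, and this reckoning stops there. Below that ratio, impurity is the limiting reagent, and the working enzyme is positive.
- The forecast gives target at 95 %, below this reckoning: “Either way, target holds most of the material”.
- The flask gives target at 98.6 %, with substrate at 1.00 %.

    enzyme + impurity → spent catalyst (k = 14000 /M/s)
    substrate + enzyme → target + enzyme, rate k2*[substrate]^2*[enzyme]/(1 + ([substrate]/Kh2)^2) (30.2 mM, k = 4.35 × 10⁵ /M²/s)
    2 substrate → self-condensation product (k = 0.00328 /M/s)

- In the flask, impurity and enzyme reacted early: at 2.00 min impurity stands at 0.0494 % of its charge and enzyme at 29.3 % of the catalyst charged, against 29.2 % reckoned from the working enzyme, and while enzyme stood at that level, with 29.2 % at 20.0 min, substrate fell from 9.62 % to 1.00 %. A neighbour flask with 16.0 µM of impurity reckons to a working enzyme of −3.00 µM, an excess of impurity, and it ends with enzyme at 0 %, impurity at 18.8 % of its charge, against 18.8 % from that excess, and target at 53.1 %.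

(The readings stem from a simulated flask on assumed constants, noise included.)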